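**Plan**

- The C5 and C8 phenols are masked as MOM ethers and the quinone is taken back to a 4-methoxy-1-naphthol.
- The ring C1–C2–C3–C4–C4a–C8a then has oxygen on C1 and C4, one carbon substituent on C2 and a fused benzene ring oxygenated at C5 and C8. This is the pattern that a chromium aryl(methoxy)carbene, a terminal alkyne and CO assemble, so the ring is cut at C3–C4, C1–C2 and C1–C8a.
- The alkyne already carries the whole side chain. It is cut at the ester C–O bond into an (R)-propargylic alcohol and 3-acetoxy-3-methylbutanoic acid, and the alcohol is traced to an ynone made from a Weinreb amide and an acetylide.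
- Forward: carbene complex from hydroquinone (2 steps); alkynyl ester from 4-methylpent-3-enoic acid (5 steps, plus 1 for the acid); the benzannulation closes the only new ring; oxidation and MOM removal finish.
- The single stereocentre (C1′, R) is set by Noyori transfer hydrogenation of the ynone with the (R,R)-catalyst. No bond to it is made or broken afterwards.

Key step: step 9

Remark: ring atoms are numbered as in the naphthoquinone (C1 and C4 carbonyls, side chain on C2, hydroxyls on C5 and C8). The naphthazarin is written as the tautomer of the target SMILES; its tautomers are one compound.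

**Route**

Step 1
Reactants: 1 hydroquinone
Product: 2 1,4-bis(methoxymethoxy)benzene
Conditions: NaH, DMF, 0 °C; MOMCl, 0 °C to rt
Reagents that add atoms: chloromethyl methyl ether, COCCl
Why: Williamson-type O-alkylation of the bis-phenoxide gives the bis-acetal, whose MOM groups direct the later ortho-lithiation, tolerate the organometallic and oxidative steps and leave under mild acid.

Step 2
Reactants: 2 1,4-bis(methoxymethoxy)benzene; 3 chromium hexacarbonyl
Product: 6 pentacarbonyl{[2,5-bis(methoxymethoxy)phenyl](methoxy)methylidene}chromium, via aryllithium 4 (not isolated), via lithium acylchromate 5 (not isolated)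
Conditions: n-BuLi, TMEDA, THF, 0 °C to rt; Cr(CO)6, THF, 0 °C to rt; Me3OBF4, CH2Cl2, 0 °C
Reagents that add atoms: trimethyloxonium tetrafluoroborate, C[O+](C)C.F[B-](F)(F)F
Why: Fischer carbene synthesis: MOM-directed ortho-lithiation (all four ring CH positions are equivalent) gives 4, which adds to a CO ligand to give acylate 5, and O-methylation of the acylate oxygen gives the methoxycarbene.

Step 3
Reactants: 7 4-methylpent-3-enoic acid
Product: 9 N-methoxy-N,4-dimethylpent-3-enamide, via acylimidazole 8 (not isolated)
Conditions: CDI, CH2Cl2, 0 °C to rt; MeNH(OMe)·HCl, rt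
Reagents that add atoms: N,O-dimethylhydroxylamine hydrochloride, CNOC.Cl
Why: Weinreb amide formation through the acylimidazole is an activation without added strong base, under which the β,γ-double bond should not move into conjugation.

Step 4
Reactants: 9 N-methoxy-N,4-dimethylpent-3-enamide
Product: 10 6-methyl-1-(trimethylsilyl)hept-5-en-1-yn-3-one
Conditions: TMSC≡CH, n-BuLi, THF, −78 °C; add 9, −78 to −20 °C; AcOH, −78 °C
Reagents that add atoms: ethynyltrimethylsilane, C#C[Si](C)(C)C
Why: Weinreb ketone synthesis: the lithium acetylide adds only once because the N-methoxy chelate holds the tetrahedral adduct until the cold acidic quench, which also keeps the skipped enynone away from base.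

Step 5
Reactants: 10 6-methyl-1-(trimethylsilyl)hept-5-en-1-yn-3-one
Product: 11 (R)-6-methyl-1-(trimethylsilyl)hept-5-en-1-yn-3-ol
Conditions: Ru[(R,R)-TsDPEN](p-cymene) (1–2 mol %), i-PrOH, rt
Reagents that add atoms: none
Why: Noyori asymmetric transfer hydrogenation of an alkynyl ketone without added base: the (R,R)-catalyst passes hydride and the N–H proton through a six-membered transition state to the Si face of the carbonyl, the alkynyl group taking the place an aryl group takes beside the η6-arene, which sets the (R) carbinol centre.

Step 6
Reactants: 11 (R)-6-methyl-1-(trimethylsilyl)hept-5-en-1-yn-3-ol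
Product: 12 (R)-6-methylhept-5-en-1-yn-3-ol
Conditions: K2CO3 (cat.), MeOH, 0 °C to rt
Reagents that add atoms: none
Why: Base-catalysed methanolysis of the alkynyl C–Si bond (protodesilylation) frees the terminal alkyne before any base-sensitive ester is present and does not touch the carbinol centre.

Step 7
Reactants: 13 3-hydroxy-3-methylbutanoic acid
Product: 14 3-acetoxy-3-methylbutanoic acid
Conditions: Ac2O, Et3N, DMAP (cat.), CH2Cl2, rt; then H2O
Reagents that add atoms: acetic anhydride, CC(=O)OC(C)=O
Why: DMAP-catalysed (Steglich-type) acetylation is the standard acylation of a tertiary alcohol, and the aqueous finish returns any mixed anhydride at the carboxyl group to the free acid.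

Step 8
Reactants: 12 (R)-6-methylhept-5-en-1-yn-3-ol; 14 3-acetoxy-3-methylbutanoic acid
Product: 15 (R)-6-methylhept-5-en-1-yn-3-yl 3-acetoxy-3-methylbutanoate
Conditions: DCC, DMAP (5 mol %), CH2Cl2, 0 °C to rt
Reagents that add atoms: none
Why: Steglich esterification acylates the unhindered propargylic alcohol at oxygen, so the C–O bond of the stereocentre is never broken and (R) is retained, while low DMAP loading at 0 °C limits β-elimination of acetate from the activated acid.

Step 9
Reactants: 6 pentacarbonyl{[2,5-bis(methoxymethoxy)phenyl](methoxy)methylidene}chromium; 15 (R)-6-methylhept-5-en-1-yn-3-yl 3-acetoxy-3-methylbutanoate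
Product: 17 (R)-1-[1-hydroxy-4-methoxy-5,8-bis(methoxymethoxy)naphthalen-2-yl]-4-methylpent-3-enyl 3-acetoxy-3-methylbutanoate, via tricarbonylchromium naphthol complex 16 (not isolated)
Conditions: 6 (1.3 equiv), 15 (1.0 equiv), degassed THF (0.05 M), 50 °C, Ar; then air, Et2O, rt; filtration through silica; 17 used at once
Reagents that add atoms: none
Why: Dötz benzannulation: after loss of one CO from 6 (helped by the ortho MOM oxygen) the alkyne of 15 inserts into Cr=C with its CH end bonding to the carbene carbon (C4–C3), CO then inserts into the new vinylcarbene to give an η4-vinylketene (C2–C1), and the ketene carbon closes onto the one free ortho carbon of the aryl ring (C1–C8a). The six-membered ring closes by 6π-electrocyclisation of this aryl-vinylketene, and enolisation gives the Cr(CO)3-bound 4-methoxy-1-naphthol 16, from which air removes the metal. No stereocentre is formed, and the propargylic centre takes no part in any bond change while neutral THF at 50 °C should leave both esters untouched. The selectivity needed is chemoselectivity for the phenol over indene, cyclobutenone and furan products, which chromium, a methoxycarbene, a terminal alkyne and THF at moderate dilution favour, and the OMOM group on the other ortho carbon leaves only one site for ring closure. The sense of alkyne insertion (large group next to the CO-derived carbon) is expected but not essential, because the C5/C8 ring is symmetrically substituted and either regioisomer would give the same quinone in step 10. The alkene is held in a 1,5-enyne, so cyclopropanation by the vinylcarbene would require a bicyclo[2.1.0]pentane and should not compete.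

Step 10
Reactants: 17 (R)-1-[1-hydroxy-4-methoxy-5,8-bis(methoxymethoxy)naphthalen-2-yl]-4-methylpent-3-enyl 3-acetoxy-3-methylbutanoate
Product: 18 (R)-1-[5,8-bis(methoxymethoxy)-1,4-dioxo-1,4-dihydronaphthalen-2-yl]-4-methylpent-3-enyl 3-acetoxy-3-methylbutanoate
Conditions: PhI(OAc)2 (1.1 equiv), MeCN/H2O (2:1), 0 °C
Reagents that add atoms: water, O
Why: Hypervalent-iodine oxidation of a p-methoxyphenol: ligand exchange at the naphthol oxygen, attack of water at the methoxy-bearing C4 and loss of methanol from the hemiketal give the 1,4-quinone, while the bis-MOM ring (no free OH) and the alkene should be left alone.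

Step 11
Reactants: 18 (R)-1-[5,8-bis(methoxymethoxy)-1,4-dioxo-1,4-dihydronaphthalen-2-yl]-4-methylpent-3-enyl 3-acetoxy-3-methylbutanoate
Product: 19 (R)-1-(5,8-dihydroxy-1,4-dioxo-1,4-dihydronaphthalen-2-yl)-4-methylpent-3-enyl 3-acetoxy-3-methylbutanoate
Conditions: NaHSO4·SiO2, wet CH2Cl2, rt
Reagents that add atoms: none
Why: Acid-catalysed acetal hydrolysis of the two aryl MOM ethers on a weakly acidic solid in a non-nucleophilic solvent, where each freed phenol is held by a hydrogen bond to the peri carbonyl and neither ester nor the trisubstituted alkene should react.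

**Compound list**

1 | hydroquinone | Oc1ccc(O)cc1 | starting material
2 | 1,4-bis(methoxymethoxy)benzene | COCOc1ccc(OCOC)cc1 | intermediate
3 | chromium hexacarbonyl | O=C=[Cr](=C=O)(=C=O)(=C=O)(=C=O)=C=O | starting material
4 | [2,5-bis(methoxymethoxy)phenyl]lithium | [Li]c1cc(OCOC)ccc1OCOC | intermediate
5 | lithium pentacarbonyl[2,5-bis(methoxymethoxy)benzoyl]chromate | [Li+].COCOc1ccc(OCOC)c(c1)C([O-])=[Cr](=C=O)(=C=O)(=C=O)(=C=O)=C=O | intermediate
6 | pentacarbonyl{[2,5-bis(methoxymethoxy)phenyl](methoxy)methylidene}chromium | COCOc1ccc(OCOC)c(c1)C(OC)=[Cr](=C=O)(=C=O)(=C=O)(=C=O)=C=O | intermediate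
7 | 4-methylpent-3-enoic acid | CC(C)=CCC(=O)O | starting material
8 | 1-(4-methylpent-3-enoyl)imidazole | CC(C)=CCC(=O)n1ccnc1 | intermediate
9 | N-methoxy-N,4-dimethylpent-3-enamide | CC(C)=CCC(=O)N(C)OC | intermediate
10 | 6-methyl-1-(trimethylsilyl)hept-5-en-1-yn-3-one | CC(C)=CCC(=O)C#C[Si](C)(C)C | intermediate
11 | (R)-6-methyl-1-(trimethylsilyl)hept-5-en-1-yn-3-ol | O[C@H](CC=C(C)C)C#C[Si](C)(C)C | intermediate
12 | (R)-6-methylhept-5-en-1-yn-3-ol | O[C@H](CC=C(C)C)C#C | intermediate
13 | 3-hydroxy-3-methylbutanoic acid | CC(C)(O)CC(=O)O | starting material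
14 | 3-acetoxy-3-methylbutanoic acid | CC(=O)OC(C)(C)CC(=O)O | intermediate
15 | (R)-6-methylhept-5-en-1-yn-3-yl 3-acetoxy-3-methylbutanoate | CC(=O)OC(C)(C)CC(=O)O[C@H](CC=C(C)C)C#C | intermediate
16 | tricarbonylchromium complex of naphthol 17 (η6, metal on the newly formed ring) | CC(=O)OC(C)(C)CC(=O)O[C@H](CC=C(C)C)c1cc(OC)c2c(OCOC)ccc(OCOC)c2c1O.O=C=[Cr](=C=O)=C=O | intermediate
17 | (R)-1-[1-hydroxy-4-methoxy-5,8-bis(methoxymethoxy)naphthalen-2-yl]-4-methylpent-3-enyl 3-acetoxy-3-methylbutanoate | CC(=O)OC(C)(C)CC(=O)O[C@H](CC=C(C)C)c1cc(OC)c2c(OCOC)ccc(OCOC)c2c1O | intermediate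
18 | (R)-1-[5,8-bis(methoxymethoxy)-1,4-dioxo-1,4-dihydronaphthalen-2-yl]-4-methylpent-3-enyl 3-acetoxy-3-methylbutanoate | CC(=O)OC(C)(C)CC(=O)O[C@H](CC=C(C)C)C1=CC(=O)c2c(OCOC)ccc(OCOC)c2C1=O | intermediate
19 | (R)-1-(5,8-dihydroxy-1,4-dioxo-1,4-dihydronaphthalen-2-yl)-4-methylpent-3-enyl 3-acetoxy-3-methylbutanoate | CC(=O)OC(C)(C)CC(=O)O[C@H](CC=C(C)C)C1=CC(=O)c2c(O)ccc(O)c2C1=O | target

**Step count**

Total steps: 11.
Longest linear sequence: 8 steps (steps 3, 4, 5, 6, 8, 9, 10, 11, from acid 7 to target 19).

**Steps most likely to fail**

1. Step 9. The vinylcarbene/vinylketene may partition to indene, cyclobutenone or furan products. The side-chain ester, benzylic to a very electron-rich naphthol, may also ionise (loss of the carboxylate towards an o-quinone methide) or shift to the naphthol oxygen during annulation or decomplexation. The fallback moves the ester to a later stage; it sets out from 12 and returns at 18. Alcohol 12 would be silylated (TBSCl, imidazole, DMF) to the TBS ether F1. Benzannulation of F1 with 6 under the conditions of step 9 should give, through its tricarbonylchromium complex F2, the silyloxy naphthol F3; propargylic silyl ethers are established partners in this annulation and cannot ionise or migrate. Oxidation with PhI(OAc)2 in aqueous MeCN would give the silyloxy quinone F4. HF·pyridine in THF would free the side-chain alcohol F5, and Steglich esterification of F5 with 14 (DCC, DMAP, CH2Cl2, 0 °C) would give 18.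

2. Step 11. The acid needed to hydrolyse both aryl MOM ethers may first eliminate the tertiary acetate or solvolyse the side-chain ester. The fallback removes all acid-labile groups before any ester is present; it sets out from 12 (with 6) and returns at 19. The silyl ether series described under step 9 would be followed as far as the side-chain alcohol F5. Its two MOM ethers would be hydrolysed (NaHSO4·SiO2, CH2Cl2, or dilute HCl in i-PrOH) to give shikonin F6. Steglich acylation with 14 (DCC, DMAP, CH2Cl2, 0 °C) should then take place only at the side-chain hydroxyl, because both peri hydroxyls are tied up in hydrogen bonds to the quinone carbonyls, and give 19.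

3. Step 5. The skipped double bond of 10 may migrate into conjugation with the ynone under the basic ruthenium amide, or the two unsaturated ketone substituents may be discriminated poorly, giving insufficient facial selectivity. The fallback replaces asymmetric reduction by resolution; it sets out from 10 and returns at 12. Luche reduction (NaBH4, CeCl3·7H2O, MeOH, −78 °C) would give the racemic silyl alkynol F7, and K2CO3 in MeOH the racemic alkynol F8. Lipase-catalysed acylation (immobilised Candida antarctica lipase B, vinyl acetate, hexane, rt) is expected, by the empirical size rule with ethynyl as the smaller group, to convert the (S)-enantiomer into the (S)-acetate F9 and to leave (R)-alcohol 12. Alcohol 12 would be separated by chromatography and its configuration checked by Mosher ester analysis.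

**Further compounds**

F1 | step 9 | (R)-tert-butyldimethyl[(6-methylhept-5-en-1-yn-3-yl)oxy]silane | CC(C)(C)[Si](C)(C)O[C@H](CC=C(C)C)C#C
F2 | step 9 | tricarbonylchromium complex of naphthol F3 | CC(C)(C)[Si](C)(C)O[C@H](CC=C(C)C)c1cc(OC)c2c(OCOC)ccc(OCOC)c2c1O.O=C=[Cr](=C=O)=C=O
F3 | step 9 | (R)-2-[1-(tert-butyldimethylsilyloxy)-4-methylpent-3-enyl]-4-methoxy-5,8-bis(methoxymethoxy)naphthalen-1-ol | CC(C)(C)[Si](C)(C)O[C@H](CC=C(C)C)c1cc(OC)c2c(OCOC)ccc(OCOC)c2c1O
F4 | step 9 | (R)-2-[1-(tert-butyldimethylsilyloxy)-4-methylpent-3-enyl]-5,8-bis(methoxymethoxy)naphthalene-1,4-dione | CC(C)(C)[Si](C)(C)O[C@H](CC=C(C)C)C1=CC(=O)c2c(OCOC)ccc(OCOC)c2C1=O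
F5 | step 9 | (R)-2-(1-hydroxy-4-methylpent-3-enyl)-5,8-bis(methoxymethoxy)naphthalene-1,4-dione | O[C@H](CC=C(C)C)C1=CC(=O)c2c(OCOC)ccc(OCOC)c2C1=O
F6 | step 11 | shikonin, (R)-5,8-dihydroxy-2-(1-hydroxy-4-methylpent-3-enyl)naphthalene-1,4-dione | O[C@H](CC=C(C)C)C1=CC(=O)c2c(O)ccc(O)c2C1=O
F7 | step 5 | rac-6-methyl-1-(trimethylsilyl)hept-5-en-1-yn-3-ol | OC(CC=C(C)C)C#C[Si](C)(C)C
F8 | step 5 | rac-6-methylhept-5-en-1-yn-3-ol | OC(CC=C(C)C)C#C
F9 | step 5 | (S)-6-methylhept-5-en-1-yn-3-yl acetate | CC(=O)O[C@@H](CC=C(C)C)C#C
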